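**Plan**
- Retrosynthesis: the quinone goes back to the tri-O-benzyl hydroquinone chroman; O1–C2 is then cut (phenol plus primary alcohol), then C2–C3 (a CH2 inserted into a C3–B bond), and last C3–C1′ and C4–C4a together, leaving vinylboronic pinacol ester, a B-ring aryllithium and an A-ring aryl bromide.
- Enabling feature (isoflavan numbering): C3–C4 is a two-carbon bridge between B-ring C1′ and A-ring C4a, i.e. a vinyl unit flanked by two aryl groups, and the boron left on C3 is where C2 is attached.
- Forward: the two arenes are made separately (5 from 2,3-dimethoxyphenol, 12 from 2,6-dimethoxyphenol) and joined across the vinyl group; the chain is extended by C2; the pyran ring is the only ring formed and closes last through O1–C2; debenzylation and oxidation give the quinone.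
- Stereochemistry: the single stereocentre C3 (S) is set by the chiral palladium catalyst in the coupling, carried through a stereoretentive 1,2-boronate shift, and not touched afterwards.

Key step: step 10

Assumption: the sense of induction of the MandyPhos ligand is taken from simple aryl/aryl conjunctive couplings; the enantiomer that delivers (S)-16 is used, and its equally available antipode would be taken if a first run showed the opposite sense.

**Route**

Step 1
Reactants: 1 2,3-dimethoxyphenol
Product: 2 2,3-dimethoxy-1,4-benzoquinone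
Conditions: Fremy's salt (2.2 equiv), aq. KH2PO4, acetone/H2O, rt
Reagents that add atoms: potassium nitrosodisulfonate (Fremy's salt), [O]N(S(=O)(=O)[O-])S(=O)(=O)[O-].[K+].[K+]
Why: Teuber oxidation: the nitroxyl radical of Fremy's salt oxidises a phenol with a free para position to the p-benzoquinone, and C4 of 1 is unsubstituted.

Step 2
Reactants: 2 2,3-dimethoxy-1,4-benzoquinone
Product: 3 2,3-dimethoxybenzene-1,4-diol
Conditions: Na2S2O4, H2O/EtOAc, rt
Reagents that add atoms: none
Why: Dithionite reduction of a quinone to the hydroquinone is fast and leaves the methoxy groups untouched.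

Step 3
Reactants: 3 2,3-dimethoxybenzene-1,4-diol
Product: 4 1,4-bis(benzyloxy)-2,3-dimethoxybenzene
Conditions: BnBr (2.4 equiv), K2CO3, degassed DMF, N2, rt → 60 °C
Reagents that add atoms: benzyl bromide, BrCc1ccccc1
Why: Williamson ether synthesis on both phenoxides, run with exclusion of air so that the hydroquinone is not re-oxidised.

Step 4
Reactants: 4 1,4-bis(benzyloxy)-2,3-dimethoxybenzene
Product: 5 1,4-bis(benzyloxy)-5-bromo-2,3-dimethoxybenzene (the B-ring bromide)
Conditions: NBS (1.0 equiv), MeCN, 0 °C → rt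
Reagents that add atoms: N-bromosuccinimide, O=C1CCC(=O)N1Br
Why: Electrophilic aromatic bromination of a tetra-alkoxybenzene; the two free positions of symmetric 4 are equivalent, so one equivalent of NBS should give a single monobromide.

Step 5
Reactants: 6 2,6-dimethoxyphenol
Product: 7 2-(benzyloxy)-1,3-dimethoxybenzene
Conditions: BnBr, K2CO3, DMF, 60 °C
Reagents that add atoms: benzyl bromide, BrCc1ccccc1
Why: Williamson ether synthesis on the hindered but acidic syringol hydroxyl.

Step 6
Reactants: 7 2-(benzyloxy)-1,3-dimethoxybenzene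
Product: 8 3-(benzyloxy)-2,4-dimethoxybenzaldehyde
Conditions: POCl3, DMF, 80 °C; then ice/H2O
Reagents that add atoms: N,N-dimethylformamide, CN(C)C=O; water, O
Why: Vilsmeier–Haack formylation of a 1,2,3-trialkoxybenzene goes to C4 (ortho/para to the two methoxy groups, C4 and C6 being equivalent), and the medium, free of strong Lewis acid, should spare the benzyl ether.

Step 7
Reactants: 8 3-(benzyloxy)-2,4-dimethoxybenzaldehyde
Product: 10 3-(benzyloxy)-2,4-dimethoxyphenol, via aryl formate 9 (not isolated)
Conditions: mCPBA, CH2Cl2, 0 °C → rt; then K2CO3 (cat.), MeOH, rt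
Reagents that add atoms: meta-chloroperoxybenzoic acid, OOC(=O)c1cccc(Cl)c1
Why: Baeyer–Villiger (Dakin-type) oxidation: the electron-rich aryl group migrates to oxygen to give the formate, which mild methanolysis converts to the phenol.

Step 8
Reactants: 10 3-(benzyloxy)-2,4-dimethoxyphenol
Product: 11 3-(benzyloxy)-6-bromo-2,4-dimethoxyphenol
Conditions: NBS (1.0 equiv), i-Pr2NH (10 mol%), CH2Cl2, −40 → 0 °C
Reagents that add atoms: N-bromosuccinimide, O=C1CCC(=O)N1Br
Why: Amine-mediated ortho-bromination of a phenol with NBS; the hydroxyl is the strongest director, its para position carries OMe, and C6 is its only free ortho position.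

Step 9
Reactants: 11 3-(benzyloxy)-6-bromo-2,4-dimethoxyphenol
Product: 12 4-(benzyloxy)-1-bromo-3,5-dimethoxy-2-(methoxymethoxy)benzene (the A-ring bromide)
Conditions: NaH, DMF, 0 °C; MOMCl, 0 °C → rt
Reagents that add atoms: chloromethyl methyl ether, COCCl
Why: O-alkylation of the phenoxide with MOMCl (Williamson-type) gives an acetal that should survive the organolithium and palladium steps and is later removed by acid.

Step 10
Reactants: 5 1,4-bis(benzyloxy)-5-bromo-2,3-dimethoxybenzene; 13 4,4,5,5-tetramethyl-2-vinyl-1,3,2-dioxaborolane (vinylboronic acid pinacol ester); 12 4-(benzyloxy)-1-bromo-3,5-dimethoxy-2-(methoxymethoxy)benzene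
Product: 16 2-{(1S)-2-[4-(benzyloxy)-3,5-dimethoxy-2-(methoxymethoxy)phenyl]-1-[2,5-bis(benzyloxy)-3,4-dimethoxyphenyl]ethyl}-4,4,5,5-tetramethyl-1,3,2-dioxaborolane, via B-ring aryllithium 14 (not isolated), via lithium vinylboronate complex 15 (not isolated)
Conditions: 5, t-BuLi (2.0 equiv), Et2O, −78 °C; 13, −78 → 0 °C; solvent exchange to THF; Pd(OAc)2 (3 mol%), MandyPhos (3.6 mol%), KOTf (2 equiv), 12, THF, 60 °C
Reagents that add atoms: none
Why: Bromine–lithium exchange on 5 gives aryllithium 14, which adds to boron of 13 to form the four-coordinate boronate 15; oxidative addition of 12 to Pd(0)–MandyPhos and removal of bromide as insoluble KBr leave a cationic arylpalladium(II) that binds the vinyl group of 15 and induces a 1,2-shift of the B-ring aryl from boron to the α-carbon anti to palladium (C3–C1′), after which reductive elimination at the β-carbon forms C4–C4a and leaves the secondary boronic ester on C3. The closest known reaction type is the palladium-catalysed enantioselective conjunctive cross-coupling of vinylboron ate complexes with aryl halides or triflates. No ring is closed in this step. The C3 stereocentre is set in the metalate shift by enantiofacial binding of the vinylboronate to the chiral bisphosphine–palladium complex, so the ligand enantiomer alone decides that (S)-16 forms. The step needs conjunctive coupling in preference to direct aryl transfer from boron to palladium (biaryl) and to β-hydride elimination; the pinacol ate complex (a poor transmetalating partner), the electron-rich migrating aryl, the chelating ferrocenyl bisphosphine and the halide-scavenging triflate are expected to secure this.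

Step 11
Reactants: 16 the (1S)-secondary pinacol boronate from step 10
Product: 18 (2S)-3-[4-(benzyloxy)-3,5-dimethoxy-2-(methoxymethoxy)phenyl]-2-[2,5-bis(benzyloxy)-3,4-dimethoxyphenyl]propan-1-ol, via homologated boronic ester 17 (not isolated)
Conditions: BrCH2Cl (3 equiv), n-BuLi (2.5 equiv), THF, −78 °C → rt; then 2 M NaOH, 30% H2O2, 0 °C → rt
Reagents that add atoms: bromochloromethane, ClCBr; hydrogen peroxide, OO
Why: Matteson homologation: chloromethyllithium adds to boron and the secondary benzylic carbon migrates to CH2 with retention of configuration as chloride leaves, and alkaline peroxide then oxidises the primary C–B bond to C–OH without touching C3.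

Step 12
Reactants: 18 (2S)-3-[4-(benzyloxy)-3,5-dimethoxy-2-(methoxymethoxy)phenyl]-2-[2,5-bis(benzyloxy)-3,4-dimethoxyphenyl]propan-1-ol
Product: 19 3-(benzyloxy)-6-{(2S)-2-[2,5-bis(benzyloxy)-3,4-dimethoxyphenyl]-3-hydroxypropyl}-2,4-dimethoxyphenol
Conditions: conc. HCl (cat.), MeOH/THF, 45 °C
Reagents that add atoms: none
Why: Acid-catalysed methanolysis of the MOM acetal; benzyl and methyl aryl ethers and the primary alcohol are stable under these conditions.

Step 13
Reactants: 19 3-(benzyloxy)-6-{(2S)-2-[2,5-bis(benzyloxy)-3,4-dimethoxyphenyl]-3-hydroxypropyl}-2,4-dimethoxyphenol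
Product: 20 (3S)-7-(benzyloxy)-3-[2,5-bis(benzyloxy)-3,4-dimethoxyphenyl]-6,8-dimethoxy-3,4-dihydro-2H-chromene
Conditions: PPh3, DIAD, THF, 0 °C → rt
Reagents that add atoms: none
Why: Intramolecular Mitsunobu etherification: the phenol displaces the activated primary alcohol in a 6-exo-tet closure of the pyran ring (O1–C2), and C3 is not a reacting centre, so its configuration is kept.

Step 14
Reactants: 20 (3S)-7-(benzyloxy)-3-[2,5-bis(benzyloxy)-3,4-dimethoxyphenyl]-6,8-dimethoxy-3,4-dihydro-2H-chromene
Product: 22 5-[(3S)-7-hydroxy-6,8-dimethoxy-3,4-dihydro-2H-chromen-3-yl]-2,3-dimethoxycyclohexa-2,5-diene-1,4-dione, via hydroquinone 21 (not isolated)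
Conditions: H2 (1 atm), 10% Pd/C, EtOAc/MeOH, rt; filter through Celite; stir the filtrate under air, rt
Reagents that add atoms: none
Why: Hydrogenolysis cleaves the three benzyl ethers (the chroman O1–C2 bond is not benzylic), and the electron-rich p-hydroquinone autoxidises in air to the quinone whereas the A-ring monophenol does not.

**Compound list**

1 | 2,3-dimethoxyphenol | COc1cccc(O)c1OC | starting material
2 | 2,3-dimethoxy-1,4-benzoquinone | COC1=C(OC)C(=O)C=CC1=O | intermediate
3 | 2,3-dimethoxybenzene-1,4-diol | COc1c(O)ccc(O)c1OC | intermediate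
4 | 1,4-bis(benzyloxy)-2,3-dimethoxybenzene | COc1c(OCc2ccccc2)ccc(OCc2ccccc2)c1OC | intermediate
5 | 1,4-bis(benzyloxy)-5-bromo-2,3-dimethoxybenzene | Brc1cc(OCc2ccccc2)c(OC)c(OC)c1OCc1ccccc1 | intermediate
6 | 2,6-dimethoxyphenol | COc1cccc(OC)c1O | starting material
7 | 2-(benzyloxy)-1,3-dimethoxybenzene | COc1cccc(OC)c1OCc1ccccc1 | intermediate
8 | 3-(benzyloxy)-2,4-dimethoxybenzaldehyde | COc1ccc(C=O)c(OC)c1OCc1ccccc1 | intermediate
9 | 3-(benzyloxy)-2,4-dimethoxyphenyl formate | COc1ccc(OC=O)c(OC)c1OCc1ccccc1 | intermediate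
10 | 3-(benzyloxy)-2,4-dimethoxyphenol | COc1ccc(O)c(OC)c1OCc1ccccc1 | intermediate
11 | 3-(benzyloxy)-6-bromo-2,4-dimethoxyphenol | COc1cc(Br)c(O)c(OC)c1OCc1ccccc1 | intermediate
12 | 4-(benzyloxy)-1-bromo-3,5-dimethoxy-2-(methoxymethoxy)benzene | COCOc1c(Br)cc(OC)c(OCc2ccccc2)c1OC | intermediate
13 | 4,4,5,5-tetramethyl-2-vinyl-1,3,2-dioxaborolane | C=CB1OC(C)(C)C(C)(C)O1 | starting material
14 | [2,5-bis(benzyloxy)-3,4-dimethoxyphenyl]lithium | [Li]c1cc(OCc2ccccc2)c(OC)c(OC)c1OCc1ccccc1 | intermediate
15 | lithium [2,5-bis(benzyloxy)-3,4-dimethoxyphenyl](vinyl)(pinacolato)borate | [Li+].C=C[B-]1(OC(C)(C)C(C)(C)O1)c1cc(OCc2ccccc2)c(OC)c(OC)c1OCc1ccccc1 | intermediate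
16 | 2-{(1S)-2-[4-(benzyloxy)-3,5-dimethoxy-2-(methoxymethoxy)phenyl]-1-[2,5-bis(benzyloxy)-3,4-dimethoxyphenyl]ethyl}-4,4,5,5-tetramethyl-1,3,2-dioxaborolane | CC1(C)OB(OC1(C)C)[C@@H](Cc1cc(OC)c(OCc2ccccc2)c(OC)c1OCOC)c1cc(OCc2ccccc2)c(OC)c(OC)c1OCc1ccccc1 | intermediate
17 | 2-{(2S)-3-[4-(benzyloxy)-3,5-dimethoxy-2-(methoxymethoxy)phenyl]-2-[2,5-bis(benzyloxy)-3,4-dimethoxyphenyl]propyl}-4,4,5,5-tetramethyl-1,3,2-dioxaborolane | CC1(C)OB(OC1(C)C)C[C@@H](Cc1cc(OC)c(OCc2ccccc2)c(OC)c1OCOC)c1cc(OCc2ccccc2)c(OC)c(OC)c1OCc1ccccc1 | intermediate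
18 | (2S)-3-[4-(benzyloxy)-3,5-dimethoxy-2-(methoxymethoxy)phenyl]-2-[2,5-bis(benzyloxy)-3,4-dimethoxyphenyl]propan-1-ol | OC[C@@H](Cc1cc(OC)c(OCc2ccccc2)c(OC)c1OCOC)c1cc(OCc2ccccc2)c(OC)c(OC)c1OCc1ccccc1 | intermediate
19 | 3-(benzyloxy)-6-{(2S)-2-[2,5-bis(benzyloxy)-3,4-dimethoxyphenyl]-3-hydroxypropyl}-2,4-dimethoxyphenol | OC[C@@H](Cc1cc(OC)c(OCc2ccccc2)c(OC)c1O)c1cc(OCc2ccccc2)c(OC)c(OC)c1OCc1ccccc1 | intermediate
20 | (3S)-7-(benzyloxy)-3-[2,5-bis(benzyloxy)-3,4-dimethoxyphenyl]-6,8-dimethoxy-3,4-dihydro-2H-chromene | COc1c(OC)c(OCc2ccccc2)cc([C@H]2COc3c(cc(OC)c(OCc4ccccc4)c3OC)C2)c1OCc1ccccc1 | intermediate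
21 | 2-[(3S)-7-hydroxy-6,8-dimethoxy-3,4-dihydro-2H-chromen-3-yl]-5,6-dimethoxybenzene-1,4-diol | COc1c(OC)c(O)cc([C@H]2COc3c(cc(OC)c(O)c3OC)C2)c1O | intermediate
22 | 5-[(3S)-7-hydroxy-6,8-dimethoxy-3,4-dihydro-2H-chromen-3-yl]-2,3-dimethoxycyclohexa-2,5-diene-1,4-dione | COC1=C(OC)C(=O)C([C@H]2COc3c(cc(OC)c(O)c3OC)C2)=CC1=O | target

**Step count**

Total: 14 steps. Longest linear sequence: 10 steps (steps 5–9, 10, 11–14, from 2,6-dimethoxyphenol).

**Steps most likely to fail**

Step 10. Oxidative addition of the hindered, electron-rich bromide may be slow and residual halide may block the cationic pathway, so direct aryl transfer to palladium or protodeboronation could outrun the metalate shift; facial selectivity could also be low. The fallback is a reagent-controlled lithiation–borylation, which forms C3–C1′ by a 1,2-shift without palladium. Setting out from 12, Br/Li exchange (n-BuLi, THF, −78 °C) and opening of ethylene oxide (BF3·OEt2) would give 2-[4-(benzyloxy)-3,5-dimethoxy-2-(methoxymethoxy)phenyl]ethanol F1. Carbamoylation (i-Pr2NCOCl, Et3N, toluene, reflux) would give 2-[4-(benzyloxy)-3,5-dimethoxy-2-(methoxymethoxy)phenyl]ethyl N,N-diisopropylcarbamate F2. From 5, Br/Li exchange and quench with 2-isopropoxy-4,4,5,5-tetramethyl-1,3,2-dioxaborolane would give 2-[2,5-bis(benzyloxy)-3,4-dimethoxyphenyl]-4,4,5,5-tetramethyl-1,3,2-dioxaborolane F3. Deprotonation of F2 with s-BuLi/(+)-sparteine (Et2O, −78 °C), addition of F3 and warming with MgBr2·OEt2 should induce aryl migration with loss of the carbamate and rejoin the route at 16. The (+)-diamine is chosen because the pro-S selectivity of (−)-sparteine, retentive borylation and invertive migration would lead to the (R)-boronate.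

Step 8. Bromination may occur para to the C2 methoxy group (at C5) instead of ortho to the hydroxyl, a second bromine may enter, or the electron-rich phenol may be oxidised. The fallback reverses the order and lets the acetal direct a metalation. From 10, NaH/MOMCl would give 2-(benzyloxy)-1,3-dimethoxy-4-(methoxymethoxy)benzene F4. Directed ortho-lithiation next to the OMOM group (n-BuLi, TMEDA, Et2O, 0 °C) and quench with 1,2-dibromotetrachloroethane should then give 12 with the halogen placed by the directing group rather than by ring electronics.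

Step 11. The short-lived chloromethyllithium may decompose before the hindered benzylic boronate captures it, and a second insertion or butyl addition to boron may compete. The fallback attaches C2 by a stereoretentive olefination instead of a carbenoid insertion. From 16, Zweifel olefination (vinyllithium or vinylmagnesium bromide, THF; then I2, NaOMe/MeOH) would give (3R)-4-[4-(benzyloxy)-3,5-dimethoxy-2-(methoxymethoxy)phenyl]-3-[2,5-bis(benzyloxy)-3,4-dimethoxyphenyl]but-1-ene F5; the spatial arrangement is unchanged and only the CIP descriptor differs. Lemieux–Johnson cleavage (OsO4 cat., NaIO4, 2,6-lutidine, dioxane/H2O) would give (2S)-3-[4-(benzyloxy)-3,5-dimethoxy-2-(methoxymethoxy)phenyl]-2-[2,5-bis(benzyloxy)-3,4-dimethoxyphenyl]propanal F6. This configurationally labile α-aryl aldehyde would be reduced at once with NaBH4 (MeOH, 0 °C) to rejoin the route at 18.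

**Further compounds**

F1 | step 10 | 2-[4-(benzyloxy)-3,5-dimethoxy-2-(methoxymethoxy)phenyl]ethanol | OCCc1cc(OC)c(OCc2ccccc2)c(OC)c1OCOC
F2 | step 10 | 2-[4-(benzyloxy)-3,5-dimethoxy-2-(methoxymethoxy)phenyl]ethyl N,N-diisopropylcarbamate | CC(C)N(C(C)C)C(=O)OCCc1cc(OC)c(OCc2ccccc2)c(OC)c1OCOC
F3 | step 10 | 2-[2,5-bis(benzyloxy)-3,4-dimethoxyphenyl]-4,4,5,5-tetramethyl-1,3,2-dioxaborolane | CC1(C)OB(OC1(C)C)c1cc(OCc2ccccc2)c(OC)c(OC)c1OCc1ccccc1
F4 | step 8 | 2-(benzyloxy)-1,3-dimethoxy-4-(methoxymethoxy)benzene | COCOc1ccc(OC)c(OCc2ccccc2)c1OC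
F5 | step 11 | (3R)-4-[4-(benzyloxy)-3,5-dimethoxy-2-(methoxymethoxy)phenyl]-3-[2,5-bis(benzyloxy)-3,4-dimethoxyphenyl]but-1-ene | C=C[C@@H](Cc1cc(OC)c(OCc2ccccc2)c(OC)c1OCOC)c1cc(OCc2ccccc2)c(OC)c(OC)c1OCc1ccccc1
F6 | step 11 | (2S)-3-[4-(benzyloxy)-3,5-dimethoxy-2-(methoxymethoxy)phenyl]-2-[2,5-bis(benzyloxy)-3,4-dimethoxyphenyl]propanal | O=C[C@@H](Cc1cc(OC)c(OCc2ccccc2)c(OC)c1OCOC)c1cc(OCc2ccccc2)c(OC)c(OC)c1OCc1ccccc1
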